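All runs were computed with made-up constants; scatter was added.

After 2.0 h, later than the last reading of Tuesday's run at 80.0 min, we must say what stands in a flask charged with 10 mM of substrate and 10.5 mM of coupling partner, more partner than the 7.9 mM of Tuesday's run; so both the time and the charge change.

in all of them: substrate 10 mM
- Monday's: coupling partner 5.2 mM; run made earlier
- Tuesday's: coupling partner 7.9 mM; run made earlier
- flask: coupling partner 10.5 mM; time 2.0 h

- Monday's (time / min: substrate / %, mono adduct / %, other mono adduct / %): 6.00: 96, 3, 3; 20.0: 84, 7, 6; 30.0: 77, 10, 11; 50.0: 70, 15, 13; 80.0: 61, 16, 17
- Tuesday's (time / min: substrate / %, mono adduct / %, other mono adduct / %): 6.00: 91, 5, 2; 20.0: 75, 10, 13; 30.0: 69, 12, 14; 50.0: 55, 17, 18; 80.0: 44, 20, 24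

(scatter of a reading: 1.5 percentage points)

- substrate at 2.0 h, in percent of the substrate charged
- mono adduct at 2.0 h, in percent of the substrate charged
- other mono adduct at 2.0 h, in percent of the substrate charged
- double product at 2.0 h, in percent of the substrate charged



1. Each first step costs one substrate and one coupling partner, so we work with the fractions left, f_A for substrate and f_B for partner, and not with what is made. For a rate k·[substrate]·[partner], the integrated second-order law gives ln(f_B/f_A) = k(c_B − c_A)t, where c_A and c_B are the charges and t is the time.

2. Monday's run at 80.0 min has used 39.0% of its substrate, so its f_B is 25.0% and k is 0.00232 /mM/min. Tuesday's run gives f_B = 29.1% and k = 0.00246 /mM/min. Their mean, 0.00239 /mM/min, is our paired constant: the logarithm of partner's fraction left over substrate's, divided by charge difference and time.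

3. But the readings fall short of the charge, by 6.00% on Monday and 12.0% on Tuesday. If that is double product, each unit took one more partner, and k becomes 0.00393 /mM/min and 0.00685 /mM/min. These lie further apart than the first pair. A shortfall carries the scatter of 3 readings, so this is a lean, yet we keep the first pair.

4. For this flask our rule gives substrate 23.6% and partner 27.2%. Taking the mean shortfall per substrate used gives a shortfall of 14.1%, which we offer for double product. Tuesday's split of the rest gives mono adduct 28.3% and other mono adduct 34.0%.

5. The forecast differs from our reckoning: 32%, 21%, 22% and 25%, in the order asked, with the ground “The double product is taken from the mass-balance shortfall”.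

The flask gives 25.4%, 26.8%, 30.6% and 8.50%.

    substrate + coupling partner → mono adduct + by-product (k = 51.9 /M/h)
    substrate + by-product → side product (k = 70.3 /M/h)
    substrate + coupling partner → other mono adduct + by-product (k = 57.8 /M/h)
    crystals ⇌ by-product, rate k4*(cs4 - [by-product]) while solid is left; crystals form when [by-product] > cs4 (solubility = 0.520 mM, k = 3.79 /h)
    coupling partner + mono adduct → double product + by-product (k = 23.2 /M/h)
    coupling partner + other mono adduct → double product + by-product (k = 19.2 /M/h)

In this flask double product stands at 8.50% beside side product at 8.78%, against the forecast's 25%. With 29% of partner left, the flask returns a paired constant of 0.00234 /mM/min. We now read the same flask at 5.0 h: our constant gives substrate 9.95%, and that neighbouring flask holds 11.6%.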